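(All runs come from a simulation for substances that don't exist; the scatter is artificial.)

The ratio φ, the highest target reading (percent of solid substrate charged) divided by the equivalents of partner, counts target won per partner charged.

| setting | zeta | delta | theta | flask |
|---|---|---|---|---|
| solid substrate | 0.40 M | 0.60 M | 0.80 M | 0.80 M |
| partner | 0.70 equiv | 0.70 equiv | 0.35 equiv | 0.700 equiv |
| remark | run made earlier | run made earlier | run made earlier |  |
| time |  |  |  | 15 d |

| run | time / d | target / % |
|---|---|---|
| zeta | 1.67 | 8.4 |
| zeta | 2.00 | 12.1 |
| zeta | 3.00 | 18.3 |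
| zeta | 4.00 | 19.7 |
| zeta | 6.00 | 23.5 |
| zeta | 8.00 | 21.8 |
| zeta | 12.0 | 21.6 |
| delta | 1.67 | 10.2 |
| delta | 2.00 | 14.9 |
| delta | 3.00 | 21.7 |
| delta | 4.00 | 26.1 |
| delta | 6.00 | 29.1 |
| delta | 8.00 | 26.1 |
| delta | 12.0 | 22.0 |
| theta | 1.67 | 5.2 |
| theta | 2.50 | 11.2 |
| theta | 4.00 | 14.7 |
| theta | 8.00 | 15.9 |
| theta | 12.0 | 11.3 |

(scatter of a reading: 1 percentage point)

- solid, in amounts per volume of the solution: solid substrate
- at the start none of the solid substrate is in solution

- the moment within 15 d at which there is most target
- the amount of target, in percent of the solid substrate charged, at that time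

φ reads 0.336 in zeta, 0.416 in delta and 0.454 in theta. Theta shares the loading of the flask, 0.80 M, so I carry its φ, the partner yield at that loading. At 0.700 equiv I reckon 31.8% of target for the flask, give or take 2 percentage points from the scatter of the theta reading. One number is not enough: at fixed equivalents φ climbs from zeta to delta, so I hold the loading fixed. No two runs differ in equivalents at one loading, so scaling with partner is my assumption. Zeta and delta both show their highest reading at 6.00 d, and I commit to about that time.

The forecast gives 31% at 5.5 d, noting “All peaks sit near 5–7 d”.

The flask gives 31.0% at 6.08 d.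

    target → over-reaction product (k = 1.50 × 10⁻⁶ /s)
    open intermediate + second intermediate → target (k = 1.10 × 10⁻⁵ /M/s)
    partner → second intermediate (k = 3.50 × 10⁻⁵ /s)
    starting material ⇌ open intermediate (K = 0.710, k = 4.70 × 10⁻⁴ /s)
    solid substrate ⇌ starting material, rate k5*(cs5 - [starting material]) while solid is left; crystals form when [starting material] > cs5 (solubility = 0.500 M, k = 1.30 × 10⁻⁵ /s)

The flask's φ is 0.443, against 0.454 in theta. For a neighbouring flask, at 0.48 M and the same equivalents, φ interpolated between zeta and delta is 0.368, which reckons 25.7% of target. Partner is the limiting reagent of that neighbouring flask, with 0% left at the end, while 25% of the solid substrate charged remains, solid or dissolved. That neighbouring flask reaches 25.6%.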